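**Retrosynthetic overview** (disconnections listed in the order the bonds are made)
1. C11–O, then C7–C6: acid 1 → bromolactone 2 by asymmetric bromolactonization (this C–O bond fixes C10 and is later the leaving group); 2 + ring B bromide 3 (ring B is bought as a symmetric ketal) → hydroxy ketone 5.
2. C6–C11: ring A and the spiro atom are closed by trading the tertiary C–O bond of 5 for a C–C bond → diketone 7.
3. Two C(sp2)–CH3 bonds: chiral-base bis-enol triflation desymmetrizes ring B and sets C6 (9); double methylation → diene 10.
4. C3–O and C2–Br last: bromohydroxylation of the ring B alkene → 11.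

Numbering (chamigrene convention, also used for the carbons of 1, 2 and 5 by the position they end up in): ring B = C1–C5, C6 = spiro atom, ring A = C7–C11. C1 is the ring B CH2 next to C2, C3 carries the ring B methyl or oxygen, C7 the ring A methyl or oxygen, C10 the bromine, C11 the gem-dimethyl group.

Assumption: 1 and 3 are taken as catalogue chemicals. The sense of induction of the bromolactonization catalyst and of the chiral lithium amide is assigned by analogy with simpler substrates; if it proves opposite, the mirror-image (pseudo-enantiomeric) catalyst or base is used.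

**Step 1**
Reactants: 1 5-methylhex-4-enoic acid
Product: 2 (5S)-5-bromo-6,6-dimethyloxan-2-one
Conditions: NBS (1.1 equiv), cinchona amino-thiocarbamate catalyst (10 mol%, pseudo-enantiomer giving the 5S lactone), CHCl3/PhMe 1:2, −60 °C
Reagents that add atoms: N-bromosuccinimide, O=C1CCC(=O)N1Br
Why: Catalytic asymmetric bromolactonization: the chiral Lewis-base/Br+ complex differentiates the enantiotopic faces of the Me2C=CH alkene and the carboxylate opens the bromiranium at the tertiary carbon (6-endo, Markovnikov), so the C11–O bond and the (S)-C–Br stereocentre (future C10) are created together.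

**Step 2**
Reactants: 2 (5S)-5-bromo-6,6-dimethyloxan-2-one; 3 8-bromo-1,4-dioxaspiro[4.5]decane
Product: 5 (4S)-4-bromo-1-(1,4-dioxaspiro[4.5]decan-8-yl)-5-hydroxy-5-methylhexan-1-one, via Grignard reagent 4 (not isolated)
Conditions: 3, Mg, THF, rt; then 2, LaCl3·2LiCl (0.3 equiv), THF, −78 °C; pH 7 buffer quench at −78 °C
Reagents that add atoms: none
Why: Mono-addition of a Grignard reagent to a δ-lactone: with LaCl3·2LiCl the secondary alkylmagnesium adds rather than enolizes, the tetrahedral adduct survives at −78 °C so neither a second addition nor alkoxide-to-epoxide closure occurs, and buffered work-up releases the δ-hydroxy ketone with the C–Br stereocentre untouched.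

**Step 3**
Reactants: 5 (4S)-4-bromo-1-(1,4-dioxaspiro[4.5]decan-8-yl)-5-hydroxy-5-methylhexan-1-one
Product: 7 (10S)-10-bromo-11,11-dimethylspiro[5.5]undecane-3,7-dione, via spiro ketone ketal 6 (not isolated)
Conditions: TfOH (10 mol%), HFIP, 0 °C → rt; then 1 M aq HCl, THF, rt
Reagents that add atoms: water, O
Why: Proposed new method: acid-triggered oxygen-to-carbon ring transposition of a δ-hydroxy ketone (a carba-Ferrier-type relay) – in HFIP the tertiary C11–OH is ionized with anchimeric help from the vicinal bromine to a bromiranium ion (the C10–Br bond never breaks, so C10 stays S), capture by the ketone oxygen only regenerates the cyclic oxocarbenium/enol ether and is reversible, whereas the more substituted enol (C6=C7–OH) attacks C11 irreversibly through a six-membered chair (6-enolendo) transition state and forges the C6–C11 bond between two fully substituted carbons, giving ring A as a cyclohexanone whose spiro atom is not yet stereogenic because ring B is symmetric, and aqueous acid then unmasks the C3 ketone; the closest known chemistry is the solvolytic, stereospecific bromonium cyclization of enantioenriched vicinal bromochlorides in HFIP, the Reetz tert-alkylation of enol derivatives and Ferrier/Petasis–Ferrier O-to-C rearrangements.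

**Step 4**
Reactants: 7 (10S)-10-bromo-11,11-dimethylspiro[5.5]undecane-3,7-dione
Product: 9 (6S,10S)-10-bromo-11,11-dimethylspiro[5.5]undeca-2,7-diene-3,7-diyl bis(trifluoromethanesulfonate), via dilithium bis-enolate 8 (not isolated)
Conditions: (S,S)-bis(1-phenylethyl)amine (2.5 equiv), n-BuLi (2.4 equiv), LiCl (1.2 equiv), THF, −78 °C, inverse addition of 7; then PhNTf2 (2.6 equiv), −78 → 0 °C
Reagents that add atoms: N-phenylbis(trifluoromethanesulfonimide), FC(F)(F)S(=O)(=O)N(c1ccccc1)S(=O)(=O)C(F)(F)F
Why: Kinetic enolization with a chiral lithium amide (Koga–Simpkins desymmetrization of 4,4-disubstituted cyclohexanones) followed by O-triflation: ring B of 7 sits in the chair with the C7 carbonyl carbon axial, and the (S,S)-amide removes the axial C2–H (the arm that is cis to bromine across ring A) in preference to the diastereotopic C4–H, which makes the spiro atom a stereocentre (6S), while the C7 ketone can only enolize toward C8; the sense follows the 4-tert-butylcyclohexanone precedent, where the (R,R)-base gives the (S)-enol derivative.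

**Step 5**
Reactants: 9 (6S,10S)-10-bromo-11,11-dimethylspiro[5.5]undeca-2,7-diene-3,7-diyl bis(trifluoromethanesulfonate)
Product: 10 (6R,10S)-10-bromo-3,7,11,11-tetramethylspiro[5.5]undeca-2,7-diene
Conditions: MeZnCl (3 equiv), Pd(PPh3)4 (5 mol%), THF, 50 °C
Reagents that add atoms: methylzinc chloride, C[Zn]Cl
Why: Double Negishi cross-coupling of the two alkenyl triflates with retention of alkene position; the neopentyl secondary C–Br bond does not add oxidatively to zerovalent palladium under these conditions and no stereocentre is touched (6S becomes 6R only through the CIP priority change from OTf to CH3).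

**Step 6**
Reactants: 10 (6R,10S)-10-bromo-3,7,11,11-tetramethylspiro[5.5]undeca-2,7-diene
Product: 11 (2R,3R,6R,10S)-2,10-dibromo-3,7,11,11-tetramethylspiro[5.5]undec-7-en-3-ol
Conditions: NBS (1.05 equiv), THF/H2O 4:1, 0 °C, dark
Reagents that add atoms: N-bromosuccinimide, O=C1CCC(=O)N1Br; water, O
Why: Bromohydrin formation (electrophilic bromohydroxylation): Br+ is taken up reversibly, productive capture occurs at the unhindered ring B alkene (the C7=C8 alkene is flanked by the quaternary spiro atom and its bromiranium cannot be opened at the neopentyl-type C7) on the face anti to the pseudoaxial C7 arm (the C11 face), and water opens the bromiranium at the tertiary C3 from the opposite face (Markovnikov, anti), setting 2R and 3R with Br and OH trans-diequatorial.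

**Compound list**
1 | 5-methylhex-4-enoic acid | CC(C)=CCCC(=O)O | starting material
2 | (5S)-5-bromo-6,6-dimethyloxan-2-one | O=C1CC[C@H](Br)C(C)(C)O1 | intermediate
3 | 8-bromo-1,4-dioxaspiro[4.5]decane | BrC1CCC2(CC1)OCCO2 | starting material
4 | (1,4-dioxaspiro[4.5]decan-8-yl)magnesium bromide (Grignard reagent) | Br[Mg]C1CCC2(CC1)OCCO2 | intermediate
5 | (4S)-4-bromo-1-(1,4-dioxaspiro[4.5]decan-8-yl)-5-hydroxy-5-methylhexan-1-one | O=C(CC[C@H](Br)C(C)(C)O)C1CCC2(CC1)OCCO2 | intermediate
6 | (10S)-10-bromo-3,3-(ethane-1,2-diyldioxy)-11,11-dimethylspiro[5.5]undecan-7-one (spiro ketone ketal) | O=C1CC[C@H](Br)C(C)(C)C12CCC3(CC2)OCCO3 | intermediate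
7 | (10S)-10-bromo-11,11-dimethylspiro[5.5]undecane-3,7-dione | O=C1CC[C@H](Br)C(C)(C)C12CCC(=O)CC2 | intermediate
8 | dilithium (6S,10S)-10-bromo-11,11-dimethylspiro[5.5]undeca-2,7-diene-3,7-bis(olate) (dilithium bis-enolate) | [Li+].[Li+].[O-]C1=CC[C@H](Br)C(C)(C)[C@@]12CCC([O-])=CC2 | intermediate
9 | (6S,10S)-10-bromo-11,11-dimethylspiro[5.5]undeca-2,7-diene-3,7-diyl bis(trifluoromethanesulfonate) | FC(F)(F)S(=O)(=O)OC1=CC[C@H](Br)C(C)(C)[C@@]12CCC(OS(=O)(=O)C(F)(F)F)=CC2 | intermediate
10 | (6R,10S)-10-bromo-3,7,11,11-tetramethylspiro[5.5]undeca-2,7-diene | CC1=CC[C@H](Br)C(C)(C)[C@@]12CCC(C)=CC2 | intermediate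
11 | (2R,3R,6R,10S)-2,10-dibromo-3,7,11,11-tetramethylspiro[5.5]undec-7-en-3-ol | CC1=CC[C@H](Br)C(C)(C)[C@@]12CC[C@@](C)(O)[C@H](Br)C2 | target

**Step count and risks**
Total steps: 6. Longest linear sequence: 6 steps (1 → 11); 3 enters in step 2.

Step 3, the proposed ring transposition, may stall at the cyclic enol ether or lose HBr from the cation. The known-chemistry fallback sets out from 5. Exchanging the tertiary hydroxyl for chloride with HCl in dioxane/CH2Cl2 at 0 °C (chloride enters at C11 through the bromiranium, so C10 is retained) gives (4S)-4-bromo-5-chloro-1-(1,4-dioxaspiro[4.5]decan-8-yl)-5-methylhexan-1-one F1. TMSOTf/Et3N under equilibrating conditions converts it into the tetrasubstituted silyl enol ether {[(4S)-4-bromo-5-chloro-1-(1,4-dioxaspiro[4.5]decan-8-ylidene)-5-methylhexyl]oxy}trimethylsilane F2. TiCl4 in CH2Cl2 at −78 °C then closes ring A by intramolecular tert-alkylation of the silyl enol ether (Reetz alkylation, the vicinal bromide assisting ionization as in bromochloride solvolyses). Aqueous acid work-up removes the ketal and the sequence comes back to the route at 7.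

Step 4, the desymmetrizing bis-enolization, may give a poor C2/C4 ratio, or the ring A enolate may attack the γ-bromide. The fallback gives up reagent control and sets out from 7. LDA/PhNTf2 under the same inverse-addition protocol gives 9 together with its C6 epimer, (6R,10S)-10-bromo-11,11-dimethylspiro[5.5]undeca-2,7-diene-3,7-diyl bis(trifluoromethanesulfonate) F3. The two are diastereomers and are separated by chromatography; pure 9 comes back to the route at step 5, at the cost of at most half the material.

Step 6 may deliver bromine to the wrong face of ring B or react unselectively. The fallback sets out from 10 and reverses the order in which the two heteroatoms arrive. The ring B alkene is epoxidized on the C7 face (mCPBA if that face proves the intrinsically preferred one, otherwise the matched enantiomer of the Shi fructose-derived ketone with Oxone) to give (2S,3R,6R,10S)-10-bromo-2,3-epoxy-3,7,11,11-tetramethylspiro[5.5]undec-7-ene F4. Li2NiBr4 in THF then opens the epoxide at the less substituted C2 with inversion. Because oxygen now sits on the face where bromine would otherwise have gone, this gives the complementary trans-bromohydrin and comes back to the route at 11.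

**Further compounds**
F1 | step 3 | (4S)-4-bromo-5-chloro-1-(1,4-dioxaspiro[4.5]decan-8-yl)-5-methylhexan-1-one | O=C(CC[C@H](Br)C(C)(C)Cl)C1CCC2(CC1)OCCO2
F2 | step 3 | {[(4S)-4-bromo-5-chloro-1-(1,4-dioxaspiro[4.5]decan-8-ylidene)-5-methylhexyl]oxy}trimethylsilane | C[Si](C)(C)OC(CC[C@H](Br)C(C)(C)Cl)=C1CCC2(CC1)OCCO2
F3 | step 4 | (6R,10S)-10-bromo-11,11-dimethylspiro[5.5]undeca-2,7-diene-3,7-diyl bis(trifluoromethanesulfonate) | FC(F)(F)S(=O)(=O)OC1=CC[C@H](Br)C(C)(C)[C@]12CCC(OS(=O)(=O)C(F)(F)F)=CC2
F4 | step 6 | (2S,3R,6R,10S)-10-bromo-2,3-epoxy-3,7,11,11-tetramethylspiro[5.5]undec-7-ene | CC1=CC[C@H](Br)C(C)(C)[C@@]12CC[C@@]3(C)O[C@H]3C2
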